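**Retrosynthetic overview**

1. The target is reached from a ten-membered hydroxy enoate by (R)-2-methylglycidate at O9, acetate at O8, oxidation of a C12 lactol ether to the cis-fused 6,12-lactone, and last the epoxidation of Z C4=C5.
2. The ten-membered ring comes from a Grob fragmentation across C4–C9 of a cis-decalin (ring A = C10, C1, C2, C3, C4, C9; ring B = C4–C9). The strategy rests on C4 (methyl-bearing) and C9 (oxygen-bearing) lying opposite each other in the carbocycle C1–C10: Z C4=C5, the C9 oxygen and the ring-cis C10=C1 ester are what a C9-alkoxide/C5-mesylate fragmentation leaves behind.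
3. The ring B centres come from a 5,7-diene: singlet oxygen puts O5 and O8 on the β face, a Claisen shift from O5 carries C11 to C7β, and opening of the 5α,6α-epoxide by the side-chain carbonyl gives O6β (as the C12 acetal) and the 5α-OH that becomes the mesylate.
4. The cis-decalin comes from 2-methylcyclohexane-1,3-dione and methyl 3-oxopent-4-enoate: Michael addition, D-proline aldol to the cis-ketol (C4, 9β-OH), then enol triflate reduction to the C10=C1 ester.
5. Ring order: ring B (from 1), ring A (step 2), tetrahydrofuran acetal ring (step 14), ten-membered ring (step 16), γ-lactone by oxidation (step 22), C4–C5 epoxide (step 23); the glycidate epoxide arrives with acid 25.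

Key step: step 16

Remark: germacrane numbering (C1–C15) is used for every compound; β means the face of the C4 methyl group in the decalins.
Remark: the acetal carbon C12 made in step 14 is expected as a mixture of anomers; it is carried as such and disappears in step 22, so it is left undefined in the SMILES.
Remark: D-proline is assumed to give the (4R) series, by analogy with L-proline giving the (S) series of Wieland–Miescher ketones.

**Route**

Step 1
Reactants: 1 2-methylcyclohexane-1,3-dione; 2 methyl 3-oxopent-4-enoate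
Product: 3 triketone methyl 5-(1-methyl-2,6-dioxocyclohexyl)-3-oxopentanoate
Conditions: Et3N (0.1 equiv), EtOAc, 0 °C → rt
Reagents that add atoms: none
Why: Michael addition of the acidic C–H of the 1,3-dione to the vinyl ketone forms C3–C4 and the prochiral quaternary C4, and the weak amine catalyst is chosen so that the reaction should stop at the achiral triketone.

Step 2
Reactants: 3 triketone
Product: 4 cis-ketol (enol form of the β-keto ester; 4β-CH3, 9β-OH)
Conditions: D-proline (0.3 equiv), DMF, 4 °C → rt
Reagents that add atoms: none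
Why: Hajos–Parrish–Eder–Sauer–Wiechert aldol, in which the proline enamine of the side-chain keto ester attacks through C10 one of the two enantiotopic ring carbonyls under direction by the carboxylic acid, which should set C4 as R and, because the new six-membered ring can only close cis, the 9β-hydroxyl, the product being held at the ketol stage as the hydrogen-bonded enol.

Step 3
Reactants: 4 cis-ketol
Product: 5 enol triflate (C1–OTf on C1=C10)
Conditions: NaH (1.05 equiv), THF, 0 °C; PhNTf2, 0 °C → rt
Reagents that add atoms: N-phenylbis(trifluoromethanesulfonimide), O=S(=O)(N(c1ccccc1)S(=O)(=O)C(F)(F)F)C(F)(F)F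
Why: O-sulfonylation of the sodium enolate of the β-keto ester, the most acidic site, so that the tertiary alcohol and the C5 ketone should stay untouched.

Step 4
Reactants: 5 enol triflate
Product: 6 hydroxy keto enoate (cis-decalin, C10=C1 ester, C5 ketone, 9β-OH)
Conditions: Pd(OAc)2 (5 mol %), PPh3 (10 mol %), HCO2H, Bu3N, DMF, 60 °C
Reagents that add atoms: none
Why: palladium-catalysed formate reduction of an enol triflate (oxidative addition, hydride transfer from formate, reductive elimination) turns the β-keto ester into the C10=C1 enoate, whose geometry (C9 and C2 cis) is fixed by ring A.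

Step 5
Reactants: 6 hydroxy keto enoate
Product: 7 bis(trimethylsilyl) compound (C9–OSiMe3 and C5(OSiMe3)=C6)
Conditions: Me3SiOTf (2.5 equiv), Et3N, CH2Cl2, −78 → 0 °C
Reagents that add atoms: trimethylsilyl trifluoromethanesulfonate, C[Si](C)(C)OS(=O)(=O)C(F)(F)F
Why: soft enolisation and silylation, in which the enol ether can only form toward C6 because C4 is quaternary, and the tertiary alcohol is capped so that later base cannot start a retro-aldol cleavage of the C5-keto/C9-ol pair.

Step 6
Reactants: 7 bis(trimethylsilyl) compound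
Product: 8 enone (C5 ketone, C6=C7, C9–OSiMe3)
Conditions: Pd(OAc)2 (1.05 equiv), MeCN, rt
Reagents that add atoms: none
Why: Saegusa–Ito oxidation of the silyl enol ether by divalent palladium gives the ring B enone without base.

Step 7
Reactants: 8 enone
Product: 9 dienyl triflate (C5(OTf)=C6–C7=C8)
Conditions: KN(SiMe3)2 (1.1 equiv), THF, −78 °C; N-(5-chloropyridin-2-yl)bis(trifluoromethanesulfonimide), −78 °C
Reagents that add atoms: N-(5-chloropyridin-2-yl)bis(trifluoromethanesulfonimide), O=S(=O)(N(c1ccc(Cl)cn1)S(=O)(=O)C(F)(F)F)C(F)(F)F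
Why: with no α′-hydrogen at the quaternary C4 the base can only remove a γ-hydrogen at C8, and the extended enolate is O-triflated at −78 °C (vinylogous enolate triflation) before silanolate can be lost from C9.

Step 8
Reactants: 9 dienyl triflate
Product: 11 dienol (ring B 5,7-diene, free 9β-OH), via trimethylsilyl ether 10 (not isolated)
Conditions: Pd(OAc)2 (5 mol %), PPh3, HCO2H, Bu3N, DMF, 60 °C; then K2CO3, MeOH, 0 °C
Reagents that add atoms: none
Why: formate reduction of the dienyl triflate gives the 5,7-diene, and base-catalysed methanolysis of the tertiary silyl ether frees the C9 hydroxyl needed to steer the next step.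

Step 9
Reactants: 11 dienol
Product: 13 triol (5β-OH, 8β-OH, 9β-OH, C6=C7), via endoperoxide 12 (not isolated)
Conditions: O2, visible light, 5,10,15,20-tetraphenylporphyrin (1 mol %), CH2Cl2, −20 °C; then thiourea, MeOH, rt
Reagents that add atoms: dioxygen, O=O
Why: [4+2] cycloaddition of singlet oxygen to the diene (which has no allylic hydrogen for an ene reaction, and the electron-poor C10=C1 is inert) should occur on the β face, syn to the hydrogen-bonding allylic C9 hydroxyl and away from ring A, and thiourea reduction of the O–O bond then leaves the new C5 and C8 oxygens both β.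

Step 10
Reactants: 13 triol
Product: 15 8β-silyl ether (8-OSi(CH3)2C(CH3)3, 5β-OH and 9β-OH free), via stannylene acetal 14 (not isolated)
Conditions: Bu2SnO, PhMe, reflux (−H2O); then t-BuMe2SiCl, rt
Reagents that add atoms: dibutyltin oxide (tin stays in 14 only), CCCC[Sn](=O)CCCC; tert-butyldimethylsilyl chloride, CC(C)(C)[Si](C)(C)Cl
Why: stannylene acetal-mediated monosilylation, in which the tin acetal forms on the cis-8,9-diol and activates its secondary oxygen O8, so that O5–H (used next) and the tertiary O9–H stay free.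

Step 11
Reactants: 15 8β-silyl ether
Product: 17 aldehyde (7β-CH2CHO, C5=C6), via allyl vinyl ether 16 (not isolated)
Conditions: Pd(OCOCF3)2 (5 mol %), 4,7-diphenyl-1,10-phenanthroline, Et3N, butyl vinyl ether, 75 °C; then xylenes, 160 °C (sealed tube)
Reagents that add atoms: butyl vinyl ether, C=COCCCC
Why: transfer vinylation of the secondary allylic O5–H followed by a Claisen rearrangement, whose suprafacial [3,3] shift delivers C11 to C7 on the face of the departing C5–O bond (β, cis to O8) and moves the alkene to C5=C6.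

Step 12
Reactants: 17 aldehyde
Product: 18 enal (7β-C(=CH2)CHO)
Conditions: CH2=NMe2+ I− (2 equiv), Et3N, CH2Cl2, rt
Reagents that add atoms: N,N-dimethylmethyleneiminium iodide (Eschenmoser's salt), C=[N+](C)C.[I-]
Why: Mannich reaction and β-elimination of dimethylamine install the C13 methylene at the aldehyde stage, under conditions that do not enolise the ring A ester.

Step 13
Reactants: 18 enal
Product: 19 5α,6α-epoxide
Conditions: dimethyldioxirane, acetone, −20 → 0 °C
Reagents that add atoms: dimethyldioxirane, CC1(C)OO1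
Why: electrophilic epoxidation takes the only electron-rich alkene (C5=C6) and should come from the α face, away from the pseudoaxial C7 chain and the axial C9 oxygen, and only this α-epoxide can be opened by the chain in step 14.

Step 14
Reactants: 19 5α,6α-epoxide
Product: 20 acetal alcohol (cis-fused ring O6–C12H(OCH3)–C11(=CH2)–C7, 5α-OH)
Conditions: BF3·OEt2 (0.2 equiv), MeOH (5 equiv), CH2Cl2, −40 °C; Et3N
Reagents that add atoms: methanol, CO
Why: epoxide opening with neighbouring carbonyl participation, in which the side-chain carbonyl oxygen attacks C6 5-exo with inversion (trans-diaxial) and methanol traps the oxocarbenium ion, so that O6 ends β and cis to C7, the C5 oxygen stays α, and C12 is stored as a base-stable mixed acetal.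

Step 15
Reactants: 20 acetal alcohol
Product: 21 fragmentation precursor (5α-mesylate, 9β-OH, 8β-silyl ether, 6,7-fused acetal)
Conditions: MsCl (1.2 equiv), Et3N, CH2Cl2, −20 → 0 °C
Reagents that add atoms: methanesulfonyl chloride, CS(=O)(=O)Cl
Why: sulfonylation through sulfene takes the secondary C5 hydroxyl and leaves the tertiary C9 hydroxyl free, giving the nucleofuge trans to the C4 methyl.

Step 16
Reactants: 21 fragmentation precursor
Product: 22 ten-membered keto enoate (C9 ketone, ring-cis C10=C1 ester, Z C4=C5)
Conditions: KN(SiMe3)2 (1.05 equiv), THF, −78 → −20 °C; AcOH, −78 °C; crude product used at once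
Reagents that add atoms: none
Why: Deprotonation of the tertiary C9 hydroxyl gives a potassium alkoxide in which an oxygen lone pair, the C4–C9 bond and the C5–O(mesyl) bond are antiperiplanar, so C9=O forms, C4–C9 breaks, C4=C5 forms and methanesulfonate leaves in one concerted heterolytic step (Grob fragmentation; closest known type: decalin 1,3-diol monosulfonates to cyclodecenones). No ring is closed by bond formation: the ten-membered carbocycle C1–C10 is uncovered by scission of the bond shared by rings A and B, and the fused acetal ring is carried along. No stereocentre is created (C4, C5 and C9 become trigonal; C6–C8 are untouched). The step needs Z geometry at C4=C5, which is secured by the cis ring fusion and the trans C4-methyl/C5-mesylate pair: in the ring B chair with the C4 methyl, O6 and O8 equatorial, C3 is axial and the mesylate is equatorial and anti to C4–C9, so C3 and C6 end cis on the new alkene, while the C10=C1 geometry is inherited from ring A. Competing paths are weak because O6 is locked in the acetal (no epoxide), the equatorial mesylate has no antiperiplanar hydrogen (no E2) and is not aligned for oxetane closure. Base is held to one equivalent and quenched cold because the product is an alkylidene β-keto ester with acidic C2 hydrogens.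

Step 17
Reactants: 22 ten-membered keto enoate
Product: 23 (9S)-alcohol
Conditions: NaBH4, CeCl3·7H2O, MeOH, −78 °C
Reagents that add atoms: none
Why: Luche 1,2-reduction of the enone carbonyl, where the polar Felkin–Anh model (hydride anti to the C8–OSi bond, no chelation by the bulky silyl ether) predicts the 9S alcohol, trans to O8.

Step 18
Reactants: 24 [(2S)-2-methyloxiran-2-yl]methanol
Product: 25 (2R)-2-methyloxirane-2-carboxylic acid
Conditions: RuCl3 (2 mol %), NaIO4 (3 equiv), MeCN/EtOAc/H2O, 0 °C
Reagents that add atoms: water, O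
Why: RuO4-catalysed oxidation of the primary alcohol to the acid leaves the quaternary epoxide carbon untouched (the descriptor changes from S to R only through the priority rules).

Step 19
Reactants: 23 (9S)-alcohol; 25 (2R)-2-methyloxirane-2-carboxylic acid
Product: 27 9-O-(2R)-2-methylglycidate, via mixed anhydride 26 (not isolated)
Conditions: 25, 2,4,6-Cl3C6H2COCl, Et3N, THF, 0 °C; then 23, DMAP, PhMe, rt
Reagents that add atoms: 2,4,6-trichlorobenzoyl chloride (its atoms stay in 26 only), O=C(Cl)c1c(Cl)cc(Cl)cc1Cl
Why: Yamaguchi esterification acylates the hindered allylic O9 with retention at C9, and the quaternary glycidate carbon cannot epimerise.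

Step 20
Reactants: 27 9-O-glycidate
Product: 28 8-alcohol
Conditions: HF·pyridine, pyridine, THF, 0 °C → rt
Reagents that add atoms: none
Why: fluoride cleavage of the secondary silyl ether in a buffered acidic medium, in which acyl migration from O9 to O8 should be slow.

Step 21
Reactants: 28 8-alcohol
Product: 29 8-O-acetate
Conditions: Ac2O, pyridine, DMAP (5 mol %), CH2Cl2, 0 °C
Reagents that add atoms: acetic anhydride, CC(=O)OC(C)=O
Why: DMAP-catalysed acetylation caps O8 before C12 is unmasked, so that the lactol of the next step can only form on O6.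

Step 22
Reactants: 29 8-O-acetate
Product: 31 α-methylene γ-lactone (cis-fused 6,12-olide), via lactol 30 (not isolated)
Conditions: PPTS, acetone/H2O (4:1), 40 °C; then TEMPO (0.2 equiv), PhI(OAc)2, CH2Cl2, rt
Reagents that add atoms: water, O
Why: mild hydrolysis of the mixed acetal and oxoammonium (TEMPO) oxidation of the lactol give the α-methylene lactone without enolate chemistry, so the acetate, glycidate and methyl ester are not exposed to base.

Step 23
Reactants: 31 α-methylene γ-lactone
Product: 32 CNP0159450.1
Conditions: mCPBA (1.1 equiv), NaHCO3, CH2Cl2, 0 °C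
Reagents that add atoms: 3-chloroperoxybenzoic acid, OOC(=O)c1cccc(Cl)c1
Why: Prilezhaev epoxidation takes the only nucleophilic alkene (C4=C5) stereospecifically (Z alkene to cis epoxide), and with H6 eclipsing the alkene to avoid allylic 1,3-strain with C3 the peracid should attack the exposed face that carries O6, giving 4R,5S.

**Compound list**

1 | 2-methylcyclohexane-1,3-dione | CC1C(=O)CCCC1=O | starting material
2 | methyl 3-oxopent-4-enoate | COC(=O)CC(=O)C=C | starting material
3 | methyl 5-(1-methyl-2,6-dioxocyclohexyl)-3-oxopentanoate | COC(=O)CC(=O)CCC1(C)C(=O)CCCC1=O | intermediate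
4 | methyl (4aR,8aS)-2,8a-dihydroxy-4a-methyl-5-oxo-3,4,4a,5,6,7,8,8a-octahydronaphthalene-1-carboxylate (cis-ketol, enol form) | COC(=O)C1=C(O)CC[C@@]2(C)C(=O)CCC[C@@]12O | intermediate
5 | enol triflate of 4 (C1–OSO2CF3) | COC(=O)C1=C(OS(=O)(=O)C(F)(F)F)CC[C@@]2(C)C(=O)CCC[C@@]12O | intermediate
6 | methyl (4aR,8aS)-8a-hydroxy-4a-methyl-5-oxo-3,4,4a,5,6,7,8,8a-octahydronaphthalene-1-carboxylate | COC(=O)C1=CCC[C@@]2(C)C(=O)CCC[C@@]12O | intermediate
7 | 9-O-trimethylsilyl ether, C5 trimethylsilyl enol ether of 6 | COC(=O)C1=CCC[C@@]2(C)C(O[Si](C)(C)C)=CCC[C@@]12O[Si](C)(C)C | intermediate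
8 | ring B enone (C5=O, C6=C7), 9β-OSiMe3 | COC(=O)C1=CCC[C@@]2(C)C(=O)C=CC[C@@]12O[Si](C)(C)C | intermediate
9 | dienyl triflate C5(OTf)=C6–C7=C8, 9β-OSiMe3 | COC(=O)C1=CCC[C@@]2(C)C(OS(=O)(=O)C(F)(F)F)=CC=C[C@@]12O[Si](C)(C)C | intermediate
10 | ring B 5,7-diene, 9β-OSiMe3 | COC(=O)C1=CCC[C@@]2(C)C=CC=C[C@@]12O[Si](C)(C)C | intermediate
11 | ring B 5,7-diene, 9β-OH (dienol) | COC(=O)C1=CCC[C@@]2(C)C=CC=C[C@@]12O | intermediate
12 | 5β,8β-epidioxide (endoperoxide), 9β-OH | COC(=O)C1=CCC[C@@]2(C)[C@H]3C=C[C@H](OO3)[C@@]12O | intermediate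
13 | 5β,8β,9β-triol with C6=C7 | COC(=O)C1=CCC[C@@]2(C)[C@H](O)C=C[C@H](O)[C@@]12O | intermediate
14 | 8,9-O-dibutylstannylene acetal of 13 | COC(=O)C1=CCC[C@@]2(C)[C@H](O)C=C[C@H](O3)[C@@]12O[Sn]3(CCCC)CCCC | intermediate
15 | 8β-O-tert-butyldimethylsilyl ether of 13 (5β-OH, 9β-OH free) | COC(=O)C1=CCC[C@@]2(C)[C@H](O)C=C[C@H](O[Si](C)(C)C(C)(C)C)[C@@]12O | intermediate
16 | 5β-O-vinyl ether of 15 | COC(=O)C1=CCC[C@@]2(C)[C@H](OC=C)C=C[C@H](O[Si](C)(C)C(C)(C)C)[C@@]12O | intermediate
17 | aldehyde: 7β-(2-oxoethyl), C5=C6, 8β-OTBS, 9β-OH | COC(=O)C1=CCC[C@@]2(C)C=C[C@H](CC=O)[C@H](O[Si](C)(C)C(C)(C)C)[C@@]12O | intermediate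
18 | enal: 7β-(3-oxoprop-1-en-2-yl), C5=C6 | COC(=O)C1=CCC[C@@]2(C)C=C[C@H](C(=C)C=O)[C@H](O[Si](C)(C)C(C)(C)C)[C@@]12O | intermediate
19 | 5α,6α-epoxide of 18 | COC(=O)C1=CCC[C@@]2(C)[C@H]3O[C@H]3[C@H](C(=C)C=O)[C@H](O[Si](C)(C)C(C)(C)C)[C@@]12O | intermediate
20 | acetal alcohol: 6β-O/7β-C fused 2-methoxy-3-methylenetetrahydrofuran, 5α-OH, 8β-OTBS, 9β-OH | COC(=O)C1=CCC[C@@]2(C)[C@@H](O)[C@@H]3OC(OC)C(=C)[C@@H]3[C@H](O[Si](C)(C)C(C)(C)C)[C@@]12O | intermediate
21 | fragmentation precursor: 5α-mesylate of 20 | COC(=O)C1=CCC[C@@]2(C)[C@@H](OS(C)(=O)=O)[C@@H]3OC(OC)C(=C)[C@@H]3[C@H](O[Si](C)(C)C(C)(C)C)[C@@]12O | intermediate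
22 | ten-membered 9-keto enoate, Z C4=C5, ring-cis C10=C1, 6,7-fused methyl acetal, 8-OTBS | COC(=O)/C1=C/CC/C(C)=C\[C@@H]2OC(OC)C(=C)[C@@H]2[C@H](O[Si](C)(C)C(C)(C)C)C1=O | intermediate
23 | (9S)-alcohol of 22 | COC(=O)/C1=C/CC/C(C)=C\[C@@H]2OC(OC)C(=C)[C@@H]2[C@H](O[Si](C)(C)C(C)(C)C)[C@H]1O | intermediate
24 | [(2S)-2-methyloxiran-2-yl]methanol | OC[C@@]1(C)CO1 | starting material
25 | (2R)-2-methyloxirane-2-carboxylic acid | OC(=O)[C@@]1(C)CO1 | intermediate
26 | mixed anhydride of 25 and 2,4,6-trichlorobenzoic acid | O=C(OC(=O)c1c(Cl)cc(Cl)cc1Cl)[C@@]1(C)CO1 | intermediate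
27 | 9-O-[(2R)-2-methyloxirane-2-carbonyl] ester of 23 | COC(=O)/C1=C/CC/C(C)=C\[C@@H]2OC(OC)C(=C)[C@@H]2[C@H](O[Si](C)(C)C(C)(C)C)[C@H]1OC(=O)[C@@]1(C)CO1 | intermediate
28 | 8-alcohol (desilylated 27) | COC(=O)/C1=C/CC/C(C)=C\[C@@H]2OC(OC)C(=C)[C@@H]2[C@H](O)[C@H]1OC(=O)[C@@]1(C)CO1 | intermediate
29 | 8-O-acetate of 28 | COC(=O)/C1=C/CC/C(C)=C\[C@@H]2OC(OC)C(=C)[C@@H]2[C@H](OC(C)=O)[C@H]1OC(=O)[C@@]1(C)CO1 | intermediate
30 | lactol (C12–OH) from 29 | COC(=O)/C1=C/CC/C(C)=C\[C@@H]2OC(O)C(=C)[C@@H]2[C@H](OC(C)=O)[C@H]1OC(=O)[C@@]1(C)CO1 | intermediate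
31 | α-methylene 6,12-lactone with Z C4=C5 (4,5-deoxy target) | COC(=O)/C1=C/CC/C(C)=C\[C@@H]2OC(=O)C(=C)[C@@H]2[C@H](OC(C)=O)[C@H]1OC(=O)[C@@]1(C)CO1 | intermediate
32 | CNP0159450.1, (4R,5S,6R,7R,8S,9S)-configured, (2R)-glycidate | C=C1C(=O)O[C@@H]2[C@H]1[C@H](OC(C)=O)[C@@H](OC(=O)[C@@]1(C)CO1)/C(C(=O)OC)=C\CC[C@@]1(C)O[C@@H]21 | target

**Step count**

Total: 23 steps. Longest linear sequence: 22 steps (steps 1–17 and 19–23; step 18 is a one-step side branch).

**Steps most likely to fail**

Step 16 (fragmentation). The fragmentation itself is well aligned; the weak point is what happens afterwards. The product is an alkylidene β-keto ester, and alkoxide that has not yet fragmented can deprotonate it at C2. That would stall conversion, and reprotonation at C10 would move the alkene out of conjugation. Silyl migration from O8 to the O9 alkoxide can also compete. The fallback lowers the oxidation level of C14 before the ring is opened. It sets out from 21: reduction of the ester with i-Bu2AlH (CH2Cl2, −78 °C) gives the C14 allylic alcohol F1. Fragmentation of F1 with KOC(CH3)3 (2.2 equiv, THF, 0 °C) gives the hydroxymethyl enone F2, whose C2 hydrogens are no longer acidified by a β-dicarbonyl. Luche reduction gives the 9,14-diol F3. TEMPO/PhI(OAc)2 oxidises only the primary allylic alcohol to the enal F4, and NaClO2 (NaH2PO4, 2-methylbut-2-ene) gives the acid F5. Me3SiCHN2 in MeOH/PhMe gives 23, where the route is rejoined.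

Step 2 (aldol). The keto ester methylene is acidic enough to cyclise without the catalyst, which would erode the enantiomeric purity, and the ketol may lose water under the reaction conditions. The fallback accepts the dehydration. It sets out from 3: cyclodehydration (D-proline, then TsOH, PhMe) gives the enone F6, which also offers a point for enrichment by crystallisation. Nucleophilic epoxidation with alkaline H2O2 (MeOH, 0 °C) should give the 9β,10β-epoxy ketone F7, cis to the angular methyl. Wharton transposition (N2H4·H2O, AcOH, MeOH, 0 °C) at the more accessible C1 carbonyl returns to the route at 6; steps 3 and 4 are then not needed.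

Step 17 (ketone reduction). In the ten-membered ring the conformation of the enone, not the Felkin–Anh preference, may decide the face of hydride delivery, which would give the C9 epimer. The fallback uses that epimer instead of fighting the selectivity. It sets out from 22: the same reduction then gives the (9R)-alcohol F8, which is esterified with inversion by a Mitsunobu reaction with acid 25 (PPh3, diisopropyl azodicarboxylate, PhMe, 0 °C). This returns to the route at 27.

**Further compounds**

F1 | step 16 | C14 allylic alcohol of 21 (ester reduced, mesylate kept) | OCC1=CCC[C@@]2(C)[C@@H](OS(C)(=O)=O)[C@@H]3OC(OC)C(=C)[C@@H]3[C@H](O[Si](C)(C)C(C)(C)C)[C@@]12O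
F2 | step 16 | ten-membered 10-(hydroxymethyl) enone | OC/C1=C/CC/C(C)=C\[C@@H]2OC(OC)C(=C)[C@@H]2[C@H](O[Si](C)(C)C(C)(C)C)C1=O
F3 | step 16 | (9S)-9,14-diol | OC/C1=C/CC/C(C)=C\[C@@H]2OC(OC)C(=C)[C@@H]2[C@H](O[Si](C)(C)C(C)(C)C)[C@H]1O
F4 | step 16 | C14 enal, 9-OH | O=C/C1=C/CC/C(C)=C\[C@@H]2OC(OC)C(=C)[C@@H]2[C@H](O[Si](C)(C)C(C)(C)C)[C@H]1O
F5 | step 16 | C14 carboxylic acid, 9-OH | OC(=O)/C1=C/CC/C(C)=C\[C@@H]2OC(OC)C(=C)[C@@H]2[C@H](O[Si](C)(C)C(C)(C)C)[C@H]1O
F6 | step 2 | methyl (4aR)-4a-methyl-2,5-dioxo-2,3,4,4a,5,6,7,8-octahydronaphthalene-1-carboxylate (enone) | COC(=O)C1=C2CCCC(=O)[C@]2(C)CCC1=O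
F7 | step 2 | 9β,10β-epoxy ketone of F6 | COC(=O)[C@@]12C(=O)CC[C@@]3(C)C(=O)CCC[C@@]13O2
F8 | step 17 | (9R)-alcohol, C9 epimer of 23 | COC(=O)/C1=C/CC/C(C)=C\[C@@H]2OC(OC)C(=C)[C@@H]2[C@H](O[Si](C)(C)C(C)(C)C)[C@@H]1O
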